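(Its constants are made up; the run is a simulation.)

The pitfall in this flask is to count every incoming ligand as one exchange made: counted so, the charges allow 75.0% of complex with two exchanged, with the incoming ligand as limiting reagent.

    starting complex + incoming ligand ⇌ leaving ligand + complex with one exchanged (K1 = 4.2, k1 = 0.23 /M/s)
    complex with one exchanged + incoming ligand ⇌ leaving ligand + complex with two exchanged (K2 = 1.1, k2 = 0.71 /M/s)
    complex with two exchanged + incoming ligand → over-reaction product (k3 = 0.021 /M/s)
    incoming ligand → decomposed reagent (k4 = 0.0033 /s)

starting complex 0.022 M; incoming ligand 0.0330 M; time 4.0 min

1. amount of complex with two exchanged at 4.0 min, in percent of the starting complex charged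
2. amount of complex with one exchanged at 4.0 min, in percent of the starting complex charged
3. amount of complex with two exchanged if the flask were left three thousand times as long, in percent of the starting complex charged

But the incoming ligand drains two ways in parallel. At the start, the first exchange acts on it as a pseudo-first-order drain of 0.00506 /s, and decomposition as a drain of 0.0033 /s. So 0.65 of a ligand decomposes for each one the first exchange takes. I carry this split over to the whole charge:

0.23 /M/s × 0.0330 M / (0.23 /M/s × 0.022 M + 0.0033 /s) = 0.908

This is the exchange budget, the exchanges per starting complex charged that the ligand pays for when all of it is shared as at the start.

The neighbour differs from this flask in one charge, 0.037 M of starting complex, and its drain through the first exchange is wider. Yet its ligand is spread over more complex, 0.892 equiv instead of 1.50, so its budget comes to 0.643, smaller than the budget of this flask. I therefore expect the neighbour to end less far along than this flask. My reckoning stops there, because a budget counts exchanges and doesn't split them between the two complexes.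

The forecast gives 17% of complex with two exchanged and 33% of complex with one exchanged, then 0% after the long wait, since “the exchanges run backward toward the starting complex”. Its first two figures count 0.670 exchanges per complex, fewer than my budget.

The simulation gives 17.2%, 33.4% and 0%, so the forecast held.

In this flask, the budget applied to the 81.2% of ligand used gives 0.737 exchanges per complex, and the leaving ligand released shows 0.694. The falling level of incoming ligand is the main reason conversion here stands at 51.4%: with that level held, it reaches 80.0%. In the neighbour, the budget on its used ligand gives 0.558. The simulation shows 0.525, with 9.67% of complex with two exchanged and 32.3% of complex with one exchanged.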